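**Remark on the chemistry:** the target is the mono-O-acetate of atromentin at one of its two equivalent quinone hydroxyls. It has no stereocentre, so no stereocontrol is needed.

## Retrosynthetic overview

1. Target 9 is reached from the symmetric dihydroxyquinone 6 (atromentin bis-benzyl ether) by one O-acetylation and O-debenzylation.
2. Key disconnection (biomimetic): in 6 the two ring bonds C3–C4 and C6–C1, each joining an aryl-bearing carbon to an oxygenated carbon, are cut. This gives two molecules of arylpyruvate ester 4, joined head to tail by a double Claisen condensation, as in the presumed biosynthesis from two 4-hydroxyphenylpyruvate units.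
3. Enabling feature: the quinone ring consists of two identical three-carbon units C(aryl)–C(O)–C(O). Each aryl-bearing ring carbon lies between two oxygenated ring carbons, and the 2,5-dihydroxy-1,4-benzoquinone is the enol tautomer of a cyclohexane-1,2,4,5-tetraone, so two 2-oxo esters minus two alcohols give it without any redox step.
4. Ester 4 comes in one step from 4-(benzyloxy)benzyl chloride and diethyl oxalate.
5. Ring order: both benzene rings are bought; the quinone ring is the only ring made and is closed last, in step 2.

Key step: step 2

## Route

Step 1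
Reactants: 1 4-(benzyloxy)benzyl chloride; 2 diethyl oxalate
Product: 4 ethyl 3-[4-(benzyloxy)phenyl]-2-oxopropanoate, via Grignard reagent 3 (not isolated)
Conditions: Mg (I2 cat.), Et2O/THF, 0 °C, dilute; then cannulated into 2 (2.5 equiv), THF, −78 °C; 1 M HCl quench at −78 °C
Reagents that add atoms: none
Why: Mono-acylation of a benzylic Grignard reagent by an oxalate diester; inverse addition at −78 °C should stop at the magnesium hemiketal, which gives the 2-oxo ester only on acidic quench, and cold, dilute Grignard formation limits Wurtz coupling.

Step 2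
Reactants: 4 ethyl 3-[4-(benzyloxy)phenyl]-2-oxopropanoate (2 equiv)
Product: 6 2,5-bis[4-(benzyloxy)phenyl]-3,6-dihydroxycyclohexa-2,5-diene-1,4-dione (atromentin bis-benzyl ether), via acyclic triketo ester 5 (not isolated)
Conditions: NaH (2.2 equiv per 4), THF (0.5 M), Ar, 0 °C → 65 °C; then 1 M HCl, 0 °C
Reagents that add atoms: none
Why: Proposed new method: with excess NaH each molecule of 4 is held as its sodium enolate, so the ketone is masked and the ester is the only electrophile; the benzylic carbon of one enolate C-acylates the ester of a second (intermolecular Claisen) to give 5, whose remaining benzylic carbon then attacks the remaining ester, with loss of two ethoxides overall. The closest known reaction types are the Claisen–Dieckmann sequence and the alkoxide-mediated self-condensation of oxalyl-derived 2-oxo esters to 3,6-dialkyl-2,5-dihydroxy-1,4-benzoquinones, and the step copies the presumed biosynthesis from two enzyme-bound 4-hydroxyphenylpyruvate units. The quinone ring is closed by a 6-exo-trig Dieckmann condensation (C-acylation of the enolate in 5), and the cyclohexane-1,2,4,5-tetraone formed should tautomerise to the dihydroxyquinone without any redox step. No stereocentre is formed. The step needs Claisen over aldol and C- over O-acylation: complete enolisation before warming removes the ketone electrophile, head-to-tail regiochemistry is inherent because each unit has one nucleophilic carbon and one acyl donor, and aldol adducts or O-acyl products should stay reversible under the ethoxide formed in situ while the product leaves the equilibria as its doubly vinylogous carboxylate dianion.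

Step 3
Reactants: 6 2,5-bis[4-(benzyloxy)phenyl]-3,6-dihydroxycyclohexa-2,5-diene-1,4-dione
Product: 7 2,5-bis[4-(benzyloxy)phenyl]-4-hydroxy-3,6-dioxocyclohexa-1,4-dien-1-yl acetate
Conditions: Et3N (2.2 equiv), CH2Cl2, −40 °C; Ac2O (1.0 equiv, slow addition), → 0 °C; cold 0.5 M HCl wash
Reagents that add atoms: acetic anhydride, CC(=O)OC(C)=O
Why: O-acylation of the bis(triethylammonium) dianion of the dihydroxyquinone (enol ester formation): the dianion is a far better nucleophile than the mono-acetate mono-anion, and any diacetate, being the strongest acyl donor present, should pass an acetyl group to remaining dianion, so one equivalent of anhydride should stop at the mono-acetate; the two hydroxyls are equivalent, so there is no regiochemical issue.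

Step 4
Reactants: 7 2,5-bis[4-(benzyloxy)phenyl]-4-hydroxy-3,6-dioxocyclohexa-1,4-dien-1-yl acetate
Product: 9 4-hydroxy-2,5-bis(4-hydroxyphenyl)-3,6-dioxocyclohexa-1,4-dien-1-yl acetate (target), via leuco hydroquinone acetate 8 (not isolated)
Conditions: H2 (1 atm), 10% Pd/C, EtOAc, rt; filtration under Ar; then air, rt
Reagents that add atoms: none
Why: Neutral hydrogenolysis of the two aryl benzyl ethers with concurrent reduction of the quinone to hydroquinone 8, followed by autoxidation of the electron-rich hydroquinone in air; the acetate is not attacked under neutral H2/Pd, and acyl migration in 8 would be harmless because the four ring oxygens of the leuco form are symmetry-equivalent, so every mono-acetate reoxidises to the same quinone.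

## Compound list

1 | 4-(benzyloxy)benzyl chloride | ClCc1ccc(OCc2ccccc2)cc1 | starting material
2 | diethyl oxalate | CCOC(=O)C(=O)OCC | starting material
3 | [4-(benzyloxy)benzyl]magnesium chloride | Cl[Mg]Cc1ccc(OCc2ccccc2)cc1 | intermediate
4 | ethyl 3-[4-(benzyloxy)phenyl]-2-oxopropanoate | CCOC(=O)C(=O)Cc1ccc(OCc2ccccc2)cc1 | intermediate
5 | ethyl 3,6-bis[4-(benzyloxy)phenyl]-2,4,5-trioxohexanoate (racemic, enolised in the flask) | CCOC(=O)C(=O)C(c1ccc(OCc2ccccc2)cc1)C(=O)C(=O)Cc1ccc(OCc2ccccc2)cc1 | intermediate
6 | 2,5-bis[4-(benzyloxy)phenyl]-3,6-dihydroxycyclohexa-2,5-diene-1,4-dione | O=C1C(O)=C(c2ccc(OCc3ccccc3)cc2)C(=O)C(O)=C1c1ccc(OCc2ccccc2)cc1 | intermediate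
7 | 2,5-bis[4-(benzyloxy)phenyl]-4-hydroxy-3,6-dioxocyclohexa-1,4-dien-1-yl acetate | CC(=O)OC1=C(c2ccc(OCc3ccccc3)cc2)C(=O)C(O)=C(c2ccc(OCc3ccccc3)cc2)C1=O | intermediate
8 | 2,4,5-trihydroxy-3,6-bis(4-hydroxyphenyl)phenyl acetate | CC(=O)Oc1c(-c2ccc(O)cc2)c(O)c(O)c(-c2ccc(O)cc2)c1O | intermediate
9 | 4-hydroxy-2,5-bis(4-hydroxyphenyl)-3,6-dioxocyclohexa-1,4-dien-1-yl acetate | CC(=O)OC1=C(c2ccc(O)cc2)C(=O)C(O)=C(c2ccc(O)cc2)C1=O | target

## Summary

Total step count: 4. Longest linear sequence: 4.

## Steps most likely to fail

**Step 2 (proposed new method).** The enolate of 4 may add to traces of non-enolised ketone (aldol addition followed by lactonisation) faster than it acylates, or the enolate–enolate Claisen step may stall. The fallback builds the diaryl quinone by cross-coupling, using known chemistry. It does not branch from an earlier numbered compound: it sets out from fresh commercial materials and comes back to the route at 6. Tetrabromo-1,4-benzoquinone (bromanil) F1 is treated with NaOMe in MeOH to give 2,5-dibromo-3,6-dimethoxy-1,4-benzoquinone F2 by addition–elimination. Double Suzuki–Miyaura coupling of F2 with [4-(benzyloxy)phenyl]boronic acid F3 (Pd(PPh3)4, K2CO3, dioxane, 90 °C) should give 2,5-bis[4-(benzyloxy)phenyl]-3,6-dimethoxy-1,4-benzoquinone F4. Hydrolysis of its two vinylogous methyl esters (aq. NaOH, dioxane, 60 °C, then HCl) should give 6.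

**Step 3.** Over-acetylation to the diacetate, or acetyl scrambling between quinone molecules during work-up, may leave a mixture of 6, 7 and diacetate. The fallback sets out from 6 and comes back at 7, by over-acetylation followed by removal of one acetate. Exhaustive acetylation of 6 (Ac2O, pyridine, rt) should give 2,5-bis[4-(benzyloxy)phenyl]-3,6-dioxocyclohexa-1,4-diene-1,4-diyl diacetate F5. One equivalent of aqueous NaHCO3 in THF at 0 °C should then cleave a single acetate, because the first hydrolysis leaves an anionic hydroxyquinone whose remaining acetate is a much poorer acyl donor.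

**Step 4.** The quinone acetate may be lost during the reduction–reoxidation sequence, by solvolysis or intermolecular acyl transfer in the leuco form, or reoxidation may be incomplete. The fallback sets out from 6 and comes back at the target 9, with the order of the last two operations reversed. Hydrogenolysis of 6 (H2, Pd/C, THF) should give 3,6-bis(4-hydroxyphenyl)benzene-1,2,4,5-tetrol (leucoatromentin) F6, which is oxidised in air without isolation to 2,5-dihydroxy-3,6-bis(4-hydroxyphenyl)cyclohexa-2,5-diene-1,4-dione (atromentin) F7. F7 is then treated with N-methylmorpholine (2 equiv) and Ac2O (1.0 equiv) in THF at −20 °C. This base should deprotonate only the two acidic quinone hydroxyls and leave the phenols neutral, so that one quinone oxygen is acetylated to give 9.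

## Further compounds

F1 | step 2 | tetrabromo-1,4-benzoquinone (bromanil) | O=C1C(Br)=C(Br)C(=O)C(Br)=C1Br
F2 | step 2 | 2,5-dibromo-3,6-dimethoxy-1,4-benzoquinone | COC1=C(Br)C(=O)C(OC)=C(Br)C1=O
F3 | step 2 | [4-(benzyloxy)phenyl]boronic acid | OB(O)c1ccc(OCc2ccccc2)cc1
F4 | step 2 | 2,5-bis[4-(benzyloxy)phenyl]-3,6-dimethoxy-1,4-benzoquinone | COC1=C(c2ccc(OCc3ccccc3)cc2)C(=O)C(OC)=C(c2ccc(OCc3ccccc3)cc2)C1=O
F5 | step 3 | 2,5-bis[4-(benzyloxy)phenyl]-3,6-dioxocyclohexa-1,4-diene-1,4-diyl diacetate | CC(=O)OC1=C(c2ccc(OCc3ccccc3)cc2)C(=O)C(OC(C)=O)=C(c2ccc(OCc3ccccc3)cc2)C1=O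
F6 | step 4 | 3,6-bis(4-hydroxyphenyl)benzene-1,2,4,5-tetrol (leucoatromentin) | Oc1ccc(cc1)-c1c(O)c(O)c(-c2ccc(O)cc2)c(O)c1O
F7 | step 4 | 2,5-dihydroxy-3,6-bis(4-hydroxyphenyl)cyclohexa-2,5-diene-1,4-dione (atromentin) | O=C1C(O)=C(c2ccc(O)cc2)C(=O)C(O)=C1c1ccc(O)cc1
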